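**Retrosynthetic overview**
1. Target 40 ⇐ acid unmasking of 39; ring C (γ-lactone, C8–C17 bond, C8 and C17 centres) is made last from keto ester 36 by a copper hydride reductive aldol lactonisation (new).
2. 36 ⇐ ring B (ten-membered) closed at C6–C7 by Ni/Cr-mediated vinyl iodide–aldehyde coupling of 30; C8 is carried as a PMB-protected carbinol and oxidised after ring closure.
3. 30 ⇐ ring-A alkyne 10: C3–C4 by asymmetric alkenylzinc addition to (Z)-3-iodo-2-methylacrolein 14, C2/C3 by hydroxyl-directed dihydroxylation, C8–C9 by alkoxyallylboration.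
4. 10 ⇐ ring A by enantioselective Diels–Alder of enal 3 with dienyl acetate 5 (C1, C10), Pd elimination to a diene and face-selective dihydroxylation (C11, C12).
5. Ring order: A (Diels–Alder), then B (ten-membered carbocycle), then C (lactone).

Assumption: atom labels follow briarane numbering (C15 = methyl on C1, C16 = methyl on C5, C17/C18/C19 = lactone α-carbon, its methyl and the carbonyl, C20 = methyl on C11); the target is (1S,2R,3R,4S,5Z,7S,8S,9R,10S,11S,12R,17S) and the SMILES strings fix the configuration of every compound.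

Step 1
Reactants: 1 (tert-butyldimethylsilyloxy)acetaldehyde; 2 2-(triphenylphosphoranylidene)propanal
Product: 3 (2E)-4-[(tert-butyldimethylsilyl)oxy]-2-methylbut-2-enal
Conditions: toluene, 80 °C
Reagents that add atoms: none
Why: Wittig olefination with an α-branched stabilised ylide gives the (E)-trisubstituted enal, the ylide reacting only with the more electrophilic aliphatic aldehyde.

Step 2
Reactants: 4 (2E)-pent-2-enal
Product: 5 (1E,3E)-penta-1,3-dien-1-yl acetate
Conditions: isopropenyl acetate, TsOH·H2O (cat.), Cu(OAc)2 (cat., inhibitor), 95 °C, acetone distilled off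
Reagents that add atoms: isopropenyl acetate, CC(=C)OC(C)=O
Why: Acid-catalysed enol-acetate exchange (dienol acetylation) under thermodynamic control gives mainly the E,E-dienyl acetate; minor geometric isomers do not react in step 3.

Step 3
Reactants: 3 (2E)-4-[(tert-butyldimethylsilyl)oxy]-2-methylbut-2-enal; 5 (1E,3E)-penta-1,3-dien-1-yl acetate
Product: 6 (1R,2S,5R,6S)-6-{[(tert-butyldimethylsilyl)oxy]methyl}-1-formyl-1,5-dimethylcyclohex-3-en-2-yl acetate
Conditions: (R)-o-tolyl oxazaborolidine (from (R)-α,α-diphenylprolinol) activated with Tf2NH (20 mol %), CH2Cl2, −78 → −40 °C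
Reagents that add atoms: none
Why: Enantioselective Diels–Alder reaction under chiral oxazaborolidinium Lewis acid catalysis: the acetoxy terminus bonds to the formyl-bearing carbon (ortho rule), the E-dienophile geometry places the formyl and CH2OTBS groups trans, and the catalyst-bound s-trans enal is attacked on its Cα-si face, which sets C1 (quaternary) and C10; the C11 and C14 centres are erased in step 4.

Step 4
Reactants: 6 Diels–Alder adduct (allylic acetate)
Product: 7 (1S,6S)-6-{[(tert-butyldimethylsilyl)oxy]methyl}-1,5-dimethylcyclohexa-2,4-diene-1-carbaldehyde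
Conditions: Pd(PPh3)4 (5 mol %), Et3N, THF, 65 °C
Reagents that add atoms: none
Why: Tsuji-type elimination: zerovalent palladium ionises the allylic acetate with inversion, and syn β-hydride elimination of H-11 (anti to the acetate because both diene termini were E) gives the conjugated diene, C1 being quaternary and offering no other β-hydrogen.

Step 5
Reactants: 7 diene aldehyde
Product: 8 (1S,4R,5S,6S)-6-{[(tert-butyldimethylsilyl)oxy]methyl}-4,5-dihydroxy-1,5-dimethylcyclohex-2-ene-1-carbaldehyde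
Conditions: OsO4 (2 mol %), NMO, acetone/H2O, 0 °C
Reagents that add atoms: N-methylmorpholine N-oxide, C[N+]1([O-])CCOCC1; water, O; osmium tetroxide (oxygen carrier), O=[Os](=O)(=O)=O
Why: Upjohn dihydroxylation attacks the more electron-rich trisubstituted C11=C12 bond of the diene on the face anti to the adjacent C10 CH2OTBS group, giving the cis-diol with C11 (S) and C12 (R).

Step 6
Reactants: 8 cis-diol aldehyde
Product: 9 (1S,4R,5S,6S)-6-{[(tert-butyldimethylsilyl)oxy]methyl}-4,5-(isopropylidenedioxy)-1,5-dimethylcyclohex-2-ene-1-carbaldehyde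
Conditions: 2-methoxypropene, PPTS (cat.), CH2Cl2, 0 °C
Reagents that add atoms: 2-methoxypropene, COC(C)=C
Why: Acid-catalysed transacetalisation closes the cis-fused acetonide, which protects C11-OH/C12-OH to the end and frees the aldehyde from any lactol form.

Step 7
Reactants: 9 acetonide aldehyde
Product: 10 1-ethynyl analogue of 9 (formyl replaced by C≡CH)
Conditions: dimethyl (1-diazo-2-oxopropyl)phosphonate, K2CO3, MeOH, 0 °C → rt
Reagents that add atoms: dimethyl (1-diazo-2-oxopropyl)phosphonate, CC(=O)C(=[N+]=[N-])P(=O)(OC)OC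
Why: Seyferth–Gilbert homologation with the Ohira–Bestmann reagent converts the non-enolisable aldehyde into the terminal alkyne (C3 added) under mild base without touching C1.

Step 8
Reactants: 11 prop-2-yn-1-ol
Product: 13 (2Z)-3-iodo-2-methylprop-2-en-1-ol, via alkenylmagnesium alkoxide 12 (not isolated)
Conditions: MeMgBr (2.5 equiv), CuI (10 mol %), THF, −10 °C → rt; then I2, −78 → 0 °C; H2O
Reagents that add atoms: methylmagnesium bromide, C[Mg]Br; iodine, II
Why: Alkoxide-directed, copper-catalysed anti-carbomagnesiation places methyl on the internal carbon and magnesium cis to the CH2O group, and iodinolysis with retention gives the Z iodide.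

Step 9
Reactants: 13 (2Z)-3-iodo-2-methylprop-2-en-1-ol
Product: 14 (2Z)-3-iodo-2-methylprop-2-enal
Conditions: MnO2, CH2Cl2, rt
Reagents that add atoms: none
Why: Allylic alcohol oxidation on MnO2 is neutral and keeps the Z geometry.

Step 10
Reactants: 10 ring-A alkyne; 14 (2Z)-3-iodo-2-methylprop-2-enal
Product: 17 (1E,3R,4Z)-5-iodo-4-methyl-1-[(1S,4R,5S,6S)-6-{[(tert-butyldimethylsilyl)oxy]methyl}-4,5-(isopropylidenedioxy)-1,5-dimethylcyclohex-2-en-1-yl]penta-1,4-dien-3-ol, via alkenylzirconocene chloride 15 (not isolated), via alkenyl(methyl)zinc 16 (not isolated)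
Conditions: Cp2Zr(H)Cl, CH2Cl2, rt; Me2Zn, toluene, −65 °C; (2R)-(+)-3-exo-morpholinoisoborneol (10 mol %), then 14, −30 → 0 °C; H2O
Reagents that add atoms: none
Why: Syn hydrozirconation gives the (E)-alkenyl metal, zirconium-to-zinc transmetalation and amino-alcohol-catalysed asymmetric alkenylzinc addition form C3–C4, the (+)-ligand directing attack to the re face of 14 so that C4 is set by the reagent.

Step 11
Reactants: 17 dienol
Product: 19 (1R,2S,3S,4Z)-5-iodo-4-methyl-1-[ring-A unit of 17]pent-4-ene-1,2,3-triol, via osmate ester 18 (not isolated)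
Conditions: OsO4 (1.05 equiv), TMEDA (1.1 equiv), CH2Cl2, −78 °C; then ethylenediamine, rt
Reagents that add atoms: osmium tetroxide, O=[Os](=O)(=O)=O
Why: Hydrogen-bond-directed dihydroxylation: the C4-OH binds the OsO4·TMEDA complex and delivers it syn to itself onto the E-C2=C3 bond (syn addition gives 2,3-threo), which sets C2 and C3 of the all-syn triol, while the iodo-alkene is electron-poor and the ring alkene hindered.

Step 12
Reactants: 19 triol
Product: 20 2,3,4-triacetate of 19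
Conditions: Ac2O, DMAP (cat.), pyridine, rt
Reagents that add atoms: acetic anhydride, CC(=O)OC(C)=O
Why: DMAP-catalysed acylation installs the three secondary acetates of the target at once and protects them for the remaining non-basic steps.

Step 13
Reactants: 20 triacetate silyl ether
Product: 21 primary alcohol (C9-OH) of 20
Conditions: HF·pyridine, pyridine/THF, 0 °C → rt
Reagents that add atoms: none
Why: Buffered fluoride cleaves the primary TBS ether selectively, acetonide, acetates and vinyl iodide being stable.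

Step 14
Reactants: 21 primary alcohol
Product: 22 C9 aldehyde (triacetate, acetonide, vinyl iodide)
Conditions: Dess–Martin periodinane, pyridine, CH2Cl2, 0 °C → rt
Reagents that add atoms: none
Why: Dess–Martin oxidation is neutral and fast, so the C10 centre next to the new aldehyde is not epimerised.

Step 15
Reactants: 22 C9 aldehyde; 23 1-methoxy-4-[(prop-2-en-1-yloxy)methyl]benzene (allyl PMB ether)
Product: 27 (8R,9R)-homoallylic alcohol (C9-OH and C8-OPMB syn; C7 vinyl), via allyllithium 24 (not isolated), via allylborane 25 (not isolated), via borinate ester 26 (not isolated)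
Conditions: 23, sBuLi, THF, −78 °C; (−)-Ipc2BOMe; BF3·OEt2; then 22, −78 °C; ethanolamine, rt
Reagents that add atoms: none
Why: Brown (Z)-γ-alkoxyallylboration through a closed chair transition state gives the syn product, and the reagent derived from (−)-Ipc2BOMe adds to the si face of the aldehyde, setting C9 (R) by reagent control (C8 is only a placeholder).

Step 16
Reactants: 27 homoallylic alcohol
Product: 28 C9 acetate of 27
Conditions: Ac2O, DMAP, pyridine, rt → 40 °C
Reagents that add atoms: acetic anhydride, CC(=O)OC(C)=O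
Why: Acylation installs the fourth acetate of the target on the hindered C9 hydroxyl before it becomes flanked by a quaternary carbon.

Step 17
Reactants: 28 terminal alkene
Product: 30 (8S,9R)-C7 aldehyde (α-OPMB, β-OAc), via vicinal diol 29 (not isolated)
Conditions: OsO4 (5 mol %), NMO, acetone/H2O, 0 °C; then NaIO4, THF/pH 7 buffer, 0 °C
Reagents that add atoms: N-methylmorpholine N-oxide, C[N+]1([O-])CCOCC1; water, O; osmium tetroxide (oxygen carrier), O=[Os](=O)(=O)=O
Why: Dihydroxylation picks the only monosubstituted alkene, and periodate glycol cleavage gives the aldehyde, which is used at once.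

Step 18
Reactants: 30 iodo aldehyde
Product: 32 (7S,8R,9R)-macrocyclic allylic alcohol (ring B closed; C7-OH, C8-OPMB, C9-OAc), via alkenylchromium dichloride 31 (not isolated)
Conditions: CrCl2 (4 equiv), (S)-N-[2-(4-isopropyl-4,5-dihydrooxazol-2-yl)-6-methylphenyl]methanesulfonamide (4.4 equiv), Et3N (4.4 equiv), NiCl2 (10 mol %), THF, 2 mM, rt; H2O
Reagents that add atoms: none
Why: Intramolecular Nozaki–Hiyama–Kishi reaction: zerovalent nickel inserts into the vinyl iodide, transmetalation to chromium gives an alkenylchromium that adds to the aldehyde at high dilution with retention of the Z geometry, and the chiral sulfonamide on chromium controls the new C7 carbinol.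

Step 19
Reactants: 32 macrocyclic alcohol
Product: 33 C7 pyruvate ester of 32
Conditions: pyruvic acid, DCC, DMAP (cat.), CH2Cl2, 0 °C
Reagents that add atoms: pyruvic acid, CC(=O)C(=O)O
Why: Steglich esterification brings in C17, C18 and C19 of the lactone on the C7 oxygen.

Step 20
Reactants: 33 pyruvate ester
Product: 34 C7 2-(triethylsilyloxy)acrylate ester
Conditions: Et3SiOTf, Et3N, CH2Cl2, −78 °C
Reagents that add atoms: triethylsilyl trifluoromethanesulfonate, CC[Si](CC)(CC)OS(=O)(=O)C(F)(F)F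
Why: Soft enolisation of the activated α-keto ester (silyl triflate plus amine) gives the silyl enol ether, acetates and acetonide being inert.

Step 21
Reactants: 34 PMB ether
Product: 35 (8R)-C8 alcohol
Conditions: DDQ, CH2Cl2/pH 7 phosphate buffer (10:1), 0 °C
Reagents that add atoms: none
Why: Oxidative PMB cleavage (benzylic hydride abstraction, hydrolysis of the oxocarbenium ion) frees C8-OH; the electron-poor silyloxyacrylate is not oxidised and the buffer keeps it from hydrolysing.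

Step 22
Reactants: 35 C8 alcohol
Product: 36 C8 ketone (C7 silyloxyacrylate, C9-OAc)
Conditions: Dess–Martin periodinane, pyridine, CH2Cl2, rt
Reagents that add atoms: none
Why: Dess–Martin oxidation under buffered conditions gives the α,α′-dioxygenated ketone without enolising C7 or C9.

Step 23
Reactants: 36 keto silyloxyacrylate
Product: 39 (7S,8S,17S)-lactone (C8-OH, C17-OSiEt3; ring C closed), via copper enolate 37 (not isolated), via silyl ether 38 (not isolated)
Conditions: Cu(OAc)2·H2O (10 mol %), 1,2-bis(diphenylphosphino)benzene (10 mol %), (Me2HSi)2O (1.5 equiv), THF, 0 °C → rt; then NH4F, MeOH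
Reagents that add atoms: none
Why: Proposed new method: a phosphine-ligated monovalent copper hydride adds hydride to the unsubstituted β-carbon of the s-cis 2-silyloxyacrylate, turning CH2 into the C18 methyl and giving a fully substituted O-bound copper enolate (methyl cis to O–Cu) held next to the activated C8 ketone; intramolecular aldol through a copper-bridged transition state (ketone oxygen towards O–Cu, the C9 arm exo and anti to C6 across the forming five-membered ring) forms the C8–C17 bond so that C17-methyl and C8-OH are cis (the trans-diol of the target) with C8 (S) and C17 (S), and the copper aldolate is turned over by Si–H; the closest known reaction type is the copper hydride-catalysed reductive aldol cyclisation of keto-enoates to β-hydroxy lactones, here extended to a 2-oxyacrylate that creates two adjacent fully substituted carbinol centres on a ten-membered ring.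

Step 24
Reactants: 39 protected lactone
Product: 40 CNP0203328.1, (1S,2R,3R,4S,5Z,7S,8S,9R,10S,11S,12R,17S)-2,3,4,9-tetraacetoxy-8,11,12,17-tetrahydroxybriara-5,13-dien-19,7-olide
Conditions: CF3CO2H/H2O (9:1), CH2Cl2, 0 °C
Reagents that add atoms: none
Why: Aqueous acid hydrolyses the cis-acetonide (via the oxocarbenium ion at the acetal carbon) and the tertiary triethylsilyl ether, while the four acetates and the lactone survive, releasing C11-OH, C12-OH and C17-OH.

**Compound list**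
1 | (tert-butyldimethylsilyloxy)acetaldehyde | O=CCO[Si](C)(C)C(C)(C)C | starting material
2 | 2-(triphenylphosphoranylidene)propanal | CC(C=O)=P(c1ccccc1)(c1ccccc1)c1ccccc1 | starting material
3 | (2E)-4-[(tert-butyldimethylsilyl)oxy]-2-methylbut-2-enal | O=C/C(C)=C/CO[Si](C)(C)C(C)(C)C | intermediate
4 | (2E)-pent-2-enal | CC/C=C/C=O | starting material
5 | (1E,3E)-penta-1,3-dien-1-yl acetate | CC(=O)O/C=C/C=C/C | intermediate
6 | (1R,2S,5R,6S)-6-{[(tert-butyldimethylsilyl)oxy]methyl}-1-formyl-1,5-dimethylcyclohex-3-en-2-yl acetate | CC(C)(C)[Si](C)(C)OC[C@H]1[C@H](C)C=C[C@H](OC(C)=O)[C@]1(C)C=O | intermediate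
7 | (1S,6S)-6-{[(tert-butyldimethylsilyl)oxy]methyl}-1,5-dimethylcyclohexa-2,4-diene-1-carbaldehyde | CC(C)(C)[Si](C)(C)OC[C@H]1C(C)=CC=C[C@]1(C)C=O | intermediate
8 | (1S,4R,5S,6S)-6-{[(tert-butyldimethylsilyl)oxy]methyl}-4,5-dihydroxy-1,5-dimethylcyclohex-2-ene-1-carbaldehyde | CC(C)(C)[Si](C)(C)OC[C@H]1[C@](C)(O)[C@H](O)C=C[C@]1(C)C=O | intermediate
9 | (1S,4R,5S,6S)-6-{[(tert-butyldimethylsilyl)oxy]methyl}-4,5-(isopropylidenedioxy)-1,5-dimethylcyclohex-2-ene-1-carbaldehyde | CC(C)(C)[Si](C)(C)OC[C@H]1[C@](C)(OC(C)(C)O2)[C@H]2C=C[C@]1(C)C=O | intermediate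
10 | 1-ethynyl analogue of 9 (ring-A alkyne, same configuration) | CC(C)(C)[Si](C)(C)OC[C@H]1[C@](C)(OC(C)(C)O2)[C@H]2C=C[C@]1(C)C#C | intermediate
11 | prop-2-yn-1-ol | C#CCO | starting material
12 | bromomagnesium (2Z)-3-(bromomagnesio)-2-methylprop-2-en-1-olate | Br[Mg]OC/C(C)=C\[Mg]Br | intermediate
13 | (2Z)-3-iodo-2-methylprop-2-en-1-ol | OC/C(C)=C\I | intermediate
14 | (2Z)-3-iodo-2-methylprop-2-enal | O=C/C(C)=C\I | intermediate
15 | (E)-alkenyl(chloro)zirconocene from 10 (Zr on C3) | CC(C)(C)[Si](C)(C)OC[C@H]1[C@](C)(OC(C)(C)O2)[C@H]2C=C[C@]1(C)/C=C/[Zr](Cl)(C3C=CC=C3)C3C=CC=C3 | intermediate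
16 | (E)-alkenyl(methyl)zinc from 10 | CC(C)(C)[Si](C)(C)OC[C@H]1[C@](C)(OC(C)(C)O2)[C@H]2C=C[C@]1(C)/C=C/[Zn]C | intermediate
17 | (1E,3R,4Z)-5-iodo-4-methyl-1-[(1S,4R,5S,6S)-6-{[(tert-butyldimethylsilyl)oxy]methyl}-4,5-(isopropylidenedioxy)-1,5-dimethylcyclohex-2-en-1-yl]penta-1,4-dien-3-ol | CC(C)(C)[Si](C)(C)OC[C@H]1[C@](C)(OC(C)(C)O2)[C@H]2C=C[C@]1(C)/C=C/[C@@H](O)/C(C)=C\I | intermediate
18 | cyclic C2,C3 osmate ester of 17 (hexavalent osmium, TMEDA chelate) | CC(C)(C)[Si](C)(C)OC[C@H]1[C@](C)(OC(C)(C)O2)[C@H]2C=C[C@]1(C)[C@@H](O[Os-2]3(=O)(=O)([N+](C)(C)CC[N+]3(C)C)O4)[C@H]4[C@@H](O)/C(C)=C\I | intermediate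
19 | (1R,2S,3S,4Z)-5-iodo-4-methyl-1-[ring-A unit of 17]pent-4-ene-1,2,3-triol (briarane C2, C3, C4 as in 40) | CC(C)(C)[Si](C)(C)OC[C@H]1[C@](C)(OC(C)(C)O2)[C@H]2C=C[C@]1(C)[C@@H](O)[C@H](O)[C@@H](O)/C(C)=C\I | intermediate
20 | 1,2,3-triacetate of 19 | CC(C)(C)[Si](C)(C)OC[C@H]1[C@](C)(OC(C)(C)O2)[C@H]2C=C[C@]1(C)[C@@H](OC(C)=O)[C@H](OC(C)=O)[C@@H](OC(C)=O)/C(C)=C\I | intermediate
21 | desilylated 20 (6-hydroxymethyl; C9-OH) | OC[C@H]1[C@](C)(OC(C)(C)O2)[C@H]2C=C[C@]1(C)[C@@H](OC(C)=O)[C@H](OC(C)=O)[C@@H](OC(C)=O)/C(C)=C\I | intermediate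
22 | C9 aldehyde: (1R,2S,3S,4Z)-1-[(1S,4R,5S,6R)-6-formyl-4,5-(isopropylidenedioxy)-1,5-dimethylcyclohex-2-en-1-yl]-5-iodo-4-methylpent-4-ene-1,2,3-triyl triacetate | O=C[C@H]1[C@](C)(OC(C)(C)O2)[C@H]2C=C[C@]1(C)[C@@H](OC(C)=O)[C@H](OC(C)=O)[C@@H](OC(C)=O)/C(C)=C\I | intermediate
23 | 1-methoxy-4-[(prop-2-en-1-yloxy)methyl]benzene | C=CCOCc1ccc(OC)cc1 | starting material
24 | (Z)-3-[(4-methoxybenzyl)oxy]allyllithium | [Li]C/C=C\OCc1ccc(OC)cc1 | intermediate
25 | [(2Z)-3-[(4-methoxybenzyl)oxy]prop-2-en-1-yl]bis[(1R,2S,3R,5R)-isopinocampheyl]borane | COc1ccc(CO/C=C\CB([C@@H]2C[C@@H]3C[C@H]([C@H]2C)C3(C)C)[C@@H]2C[C@@H]3C[C@H]([C@H]2C)C3(C)C)cc1 | intermediate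
26 | diisopinocampheylborinate ester of 27 (B on O9) | C=C[C@@H](OCc1ccc(OC)cc1)[C@H](OB([C@@H]2C[C@@H]3C[C@H]([C@H]2C)C3(C)C)[C@@H]2C[C@@H]3C[C@H]([C@H]2C)C3(C)C)[C@H]1[C@](C)(OC(C)(C)O2)[C@H]2C=C[C@]1(C)[C@@H](OC(C)=O)[C@H](OC(C)=O)[C@@H](OC(C)=O)/C(C)=C\I | intermediate
27 | 22 with the formyl group turned into (1R,2R)-1-hydroxy-2-[(4-methoxybenzyl)oxy]but-3-en-1-yl (briarane 8R,9R; other centres as in 40) | C=C[C@@H](OCc1ccc(OC)cc1)[C@H](O)[C@H]1[C@](C)(OC(C)(C)O2)[C@H]2C=C[C@]1(C)[C@@H](OC(C)=O)[C@H](OC(C)=O)[C@@H](OC(C)=O)/C(C)=C\I | intermediate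
28 | C9 acetate of 27 (tetraacetate) | C=C[C@@H](OCc1ccc(OC)cc1)[C@H](OC(C)=O)[C@H]1[C@](C)(OC(C)(C)O2)[C@H]2C=C[C@]1(C)[C@@H](OC(C)=O)[C@H](OC(C)=O)[C@@H](OC(C)=O)/C(C)=C\I | intermediate
29 | vicinal diol from the vinyl group of 28 (mixture at the new carbinol) | OCC(O)[C@@H](OCc1ccc(OC)cc1)[C@H](OC(C)=O)[C@H]1[C@](C)(OC(C)(C)O2)[C@H]2C=C[C@]1(C)[C@@H](OC(C)=O)[C@H](OC(C)=O)[C@@H](OC(C)=O)/C(C)=C\I | intermediate
30 | (8S,9R)-C7 aldehyde: seco-briarane with C7 formyl, C8-OPMB, 2,3,4,9-tetraacetoxy, (5Z)-6-iodo alkene, 11,12-acetonide | O=C[C@@H](OCc1ccc(OC)cc1)[C@H](OC(C)=O)[C@H]1[C@](C)(OC(C)(C)O2)[C@H]2C=C[C@]1(C)[C@@H](OC(C)=O)[C@H](OC(C)=O)[C@@H](OC(C)=O)/C(C)=C\I | intermediate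
31 | C6 alkenylchromium dichloride from 30 (trivalent chromium) | O=C[C@@H](OCc1ccc(OC)cc1)[C@H](OC(C)=O)[C@H]1[C@](C)(OC(C)(C)O2)[C@H]2C=C[C@]1(C)[C@@H](OC(C)=O)[C@H](OC(C)=O)[C@@H](OC(C)=O)/C(C)=C\[Cr](Cl)Cl | intermediate
32 | (7S,8R,9R)-2,3,4,9-tetraacetoxy-7-hydroxy-8-[(4-methoxybenzyl)oxy]-11,12-(isopropylidenedioxy)-17,18,19-trinorbriara-5(Z),13-diene (C1, C2, C3, C4, C10, C11, C12 as in 40) | CC(=O)O[C@@H]1[C@@H](OC(C)=O)/C(C)=C\[C@H](O)[C@@H](OCc2ccc(OC)cc2)[C@H](OC(C)=O)[C@H]2[C@](C)(OC(C)(C)O3)[C@H]3C=C[C@]2(C)[C@H]1OC(C)=O | intermediate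
33 | 7-O-pyruvoyl derivative of 32 | CC(=O)O[C@@H]1[C@@H](OC(C)=O)/C(C)=C\[C@H](OC(=O)C(C)=O)[C@@H](OCc2ccc(OC)cc2)[C@H](OC(C)=O)[C@H]2[C@](C)(OC(C)(C)O3)[C@H]3C=C[C@]2(C)[C@H]1OC(C)=O | intermediate
34 | 7-O-[2-(triethylsilyloxy)acryloyl] derivative of 32 | CC(=O)O[C@@H]1[C@@H](OC(C)=O)/C(C)=C\[C@H](OC(=O)C(=C)O[Si](CC)(CC)CC)[C@@H](OCc2ccc(OC)cc2)[C@H](OC(C)=O)[C@H]2[C@](C)(OC(C)(C)O3)[C@H]3C=C[C@]2(C)[C@H]1OC(C)=O | intermediate
35 | (8R)-8-hydroxy compound (PMB removed from 34) | CC(=O)O[C@@H]1[C@@H](OC(C)=O)/C(C)=C\[C@H](OC(=O)C(=C)O[Si](CC)(CC)CC)[C@@H](O)[C@H](OC(C)=O)[C@H]2[C@](C)(OC(C)(C)O3)[C@H]3C=C[C@]2(C)[C@H]1OC(C)=O | intermediate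
36 | 8-oxo compound: (7S,9R)-2,3,4,9-tetraacetoxy-11,12-(isopropylidenedioxy)-8-oxo-7-{[2-(triethylsilyloxy)acryloyl]oxy}-17,18,19-trinorbriara-5(Z),13-diene | CC(=O)O[C@@H]1[C@@H](OC(C)=O)/C(C)=C\[C@H](OC(=O)C(=C)O[Si](CC)(CC)CC)C(=O)[C@H](OC(C)=O)[C@H]2[C@](C)(OC(C)(C)O3)[C@H]3C=C[C@]2(C)[C@H]1OC(C)=O | intermediate
37 | copper enolate of 36 (O-bound monovalent copper, methyl cis to O–Cu, phosphine omitted) | CC(=O)O[C@@H]1[C@@H](OC(C)=O)/C(C)=C\[C@H](O/C(O[Cu])=C(/C)O[Si](CC)(CC)CC)C(=O)[C@H](OC(C)=O)[C@H]2[C@](C)(OC(C)(C)O3)[C@H]3C=C[C@]2(C)[C@H]1OC(C)=O | intermediate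
38 | 8-O-(1,1,3,3-tetramethyldisiloxanyl) ether of 39 | CC(=O)O[C@@H]1[C@@H](OC(C)=O)/C(C)=C\[C@@H]2OC(=O)[C@@](C)(O[Si](CC)(CC)CC)[C@@]2(O[Si](C)(C)O[SiH](C)C)[C@H](OC(C)=O)[C@H]2[C@](C)(OC(C)(C)O3)[C@H]3C=C[C@]2(C)[C@H]1OC(C)=O | intermediate
39 | 11,12-O-isopropylidene-17-O-triethylsilyl derivative of 40 (all centres as in 40) | CC(=O)O[C@@H]1[C@@H](OC(C)=O)/C(C)=C\[C@@H]2OC(=O)[C@@](C)(O[Si](CC)(CC)CC)[C@@]2(O)[C@H](OC(C)=O)[C@H]2[C@](C)(OC(C)(C)O3)[C@H]3C=C[C@]2(C)[C@H]1OC(C)=O | intermediate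
40 | CNP0203328.1, (1S,2R,3R,4S,5Z,7S,8S,9R,10S,11S,12R,17S)-2,3,4,9-tetraacetoxy-8,11,12,17-tetrahydroxybriara-5,13-dien-19,7-olide | CC(=O)O[C@@H]1[C@@H](OC(C)=O)/C(C)=C\[C@@H]2OC(=O)[C@@](C)(O)[C@@]2(O)[C@H](OC(C)=O)[C@H]2[C@](C)(O)[C@H](O)C=C[C@]2(C)[C@H]1OC(C)=O | target

**Step count and risks**

Total steps: 24. Longest linear sequence: 21 steps (1, 3–7, 10–24); steps 2, 8 and 9 make the two small fragments.

Three steps most likely to fail:

Step 3 (Diels–Alder). A trisubstituted enal and a moderately reactive 1-acetoxydiene may react slowly, and the level and sense of induction are not secured by a close precedent. The fallback moves stereocontrol from the catalyst to a covalently bound auxiliary on the diene. It sets out from 3 and 4 and comes back at 7. The potassium dienolate of 4 (KOtBu, THF, −78 °C) is O-acylated with (R)-O-methylmandeloyl chloride to give the chiral dienyl ester (1E,3E)-penta-1,3-dien-1-yl (2R)-2-methoxy-2-phenylacetate F1, in which the phenyl ring shields one diene face. Cycloaddition with 3 under BF3·OEt2 (CH2Cl2, −78 °C) gives the mandelate adduct F2 as the major diastereomer, which is purified. The Pd(PPh3)4/Et3N elimination of step 4 then removes the auxiliary as its acid and gives 7.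

Step 18 (ring closure and C7 configuration). Closing a ten-membered ring is demanding, and the ligand must override the intrinsic facial bias of the α-alkoxy aldehyde. The fallback sets C7 by reducing a ring ketone instead of in the C–C bond-forming event. It sets out from 30 and comes back at 32. Ligand-free closure (CrCl2, NiCl2 cat., DMSO, 2 mM) is expected to favour the Felkin product, the C7 epimer (7R)-allylic alcohol F3. Dess–Martin oxidation of the epimer mixture gives the macrocyclic enone F4. Reduction with NaBH4/CeCl3·7H2O (MeOH, −78 °C; 1,2-selective, hydride anti to the C8–OPMB bond) gives the 7,8-syn alcohol 32.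

Step 23 (proposed copper hydride reductive aldol lactonisation). Competing 1,2-reduction of the ketone, a mismatched enolate geometry or the wrong ring-fusion diastereomer are all possible. The fallback uses known lactate-enolate chemistry. It sets out from 32 and comes back at 40. The C7 hydroxyl is silylated (Et3SiOTf, 2,6-lutidine) to give the 7-O-triethylsilyl ether F5. DDQ removes the PMB group to give the C8 alcohol F6, and Dess–Martin oxidation gives the C8 ketone F7. The lithium enolate of (2R,5R)-2-tert-butyl-5-methyl-1,3-dioxolan-4-one (from (R)-lactic acid and pivalaldehyde; LDA, THF, −78 °C) is added to F7 precomplexed with MgBr2·OEt2. The enolate reacts anti to its tert-butyl group, and the ketone is attacked under chelation control by the C7 and C9 oxygens, so the 8-hydroxy-8-(dioxolanonyl) adduct F8 carries C17 (S) and C8 (R). Treatment with CF3CO2H/H2O as in step 24 removes the silyl ether, lets the C7 hydroxyl lactonise onto the dioxolanone with loss of pivalaldehyde, and cleaves the acetonide to give 40.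

Further compounds
F1 | step 3 | (1E,3E)-penta-1,3-dien-1-yl (2R)-2-methoxy-2-phenylacetate | CO[C@@H](C(=O)O/C=C/C=C/C)c1ccccc1
F2 | step 3 | (1R,2S,5R,6S)-6-{[(tert-butyldimethylsilyl)oxy]methyl}-1-formyl-1,5-dimethylcyclohex-3-en-2-yl (2R)-2-methoxy-2-phenylacetate | CC(C)(C)[Si](C)(C)OC[C@H]1[C@H](C)C=C[C@H](OC(=O)[C@H](OC)c2ccccc2)[C@]1(C)C=O
F3 | step 18 | C7 epimer of 32 (7R,8R,9R) | CC(=O)O[C@@H]1[C@@H](OC(C)=O)/C(C)=C\[C@@H](O)[C@@H](OCc2ccc(OC)cc2)[C@H](OC(C)=O)[C@H]2[C@](C)(OC(C)(C)O3)[C@H]3C=C[C@]2(C)[C@H]1OC(C)=O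
F4 | step 18 | 7-oxo macrocyclic enone from 32/F3 | CC(=O)O[C@@H]1[C@@H](OC(C)=O)/C(C)=C\C(=O)[C@@H](OCc2ccc(OC)cc2)[C@H](OC(C)=O)[C@H]2[C@](C)(OC(C)(C)O3)[C@H]3C=C[C@]2(C)[C@H]1OC(C)=O
F5 | step 23 | 7-O-triethylsilyl ether of 32 | CC(=O)O[C@@H]1[C@@H](OC(C)=O)/C(C)=C\[C@H](O[Si](CC)(CC)CC)[C@@H](OCc2ccc(OC)cc2)[C@H](OC(C)=O)[C@H]2[C@](C)(OC(C)(C)O3)[C@H]3C=C[C@]2(C)[C@H]1OC(C)=O
F6 | step 23 | 8-hydroxy-7-O-triethylsilyl compound | CC(=O)O[C@@H]1[C@@H](OC(C)=O)/C(C)=C\[C@H](O[Si](CC)(CC)CC)[C@@H](O)[C@H](OC(C)=O)[C@H]2[C@](C)(OC(C)(C)O3)[C@H]3C=C[C@]2(C)[C@H]1OC(C)=O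
F7 | step 23 | 8-oxo-7-O-triethylsilyl compound | CC(=O)O[C@@H]1[C@@H](OC(C)=O)/C(C)=C\[C@H](O[Si](CC)(CC)CC)C(=O)[C@H](OC(C)=O)[C@H]2[C@](C)(OC(C)(C)O3)[C@H]3C=C[C@]2(C)[C@H]1OC(C)=O
F8 | step 23 | 8-hydroxy-8-[(2R,4S)-2-tert-butyl-4-methyl-5-oxo-1,3-dioxolan-4-yl]-7-O-triethylsilyl adduct | CC(=O)O[C@@H]1[C@@H](OC(C)=O)/C(C)=C\[C@H](O[Si](CC)(CC)CC)[C@@](O)([C@]3(C)O[C@@H](C(C)(C)C)OC3=O)[C@H](OC(C)=O)[C@H]2[C@](C)(OC(C)(C)O3)[C@H]3C=C[C@]2(C)[C@H]1OC(C)=O
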